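**Plan**

- Cuts: the O–CH3 bond of the protected tetronic acid; the CH2–C(CH3)= bond beside the Z trisubstituted alkene (B-alkyl Suzuki–Miyaura coupling); and, in one operation, the bond from the exocyclic ylidene CH to the CH(CH3) stereocenter together with ring bonds C4–C5 and O1–C2 of the furanone.
- Enabling feature: the enol-lactone unit O1–C5(=CH–) of the furanone ring is a ketene O=C=CH– that has taken up a vinyl anion at C5 and closed through its own oxygen, and the CH(CH3) carbon next to the ylidene CH is an allyl terminus. An allyl alkynyl ether therefore gives both by a [3,3] shift.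
- Forward: aryloxy ynone, R propargylic alcohol, Z allylic alcohol, dichlorovinyl ether; then one flask builds the furanone ring ([3,3] shift, ketene capture by lithiated methyl 3-methoxy-2-methylacrylate, lactonisation); palladium/formate moves the helper alkene to the chain end and expels the helper aryloxide; hydroboration/Suzuki coupling joins the bis-furan vinyl iodide; demethylation ends the route.
- Bis-furan fragment: 3-furyllithium plus 4-bromofuran-2-carbaldehyde, deoxygenation, B-alkyl Suzuki coupling with an acrolein acetal borane, hydrolysis, Z-selective iodo-Wittig reaction.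
- Stereochemistry: the S centre by 1,3-chirality transfer from the R carbinol carbon (catalyst-controlled transfer hydrogenation); the Z ylidene from in-plane attack on the ketene beside its hydrogen; the Z trisubstituted alkene from the Z vinyl iodide with retention in the coupling.

Key step: step 7

Remark: the sense of induction in step 4 is assigned by analogy with alkynyl methyl ketones (alkynyl group in the place of an aryl group); should it prove opposite, the R,R catalyst is used instead.

Step 1
Reactants: 1 methyl propanoate; 2 methyl formate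
Product: 4 methyl (E)-3-methoxy-2-methylprop-2-enoate, via sodium formyl enolate 3 (not isolated)
Conditions: NaH, THF, 0 °C to rt; then Me2SO4, DMF, rt; distillation
Reagents that add atoms: dimethyl sulfate, COS(=O)(=O)OC
Why: Crossed Claisen condensation (formylation) and O-methylation of the enolate should give mainly the E enol ether, whose vinylic hydrogen is cis to the ester as the later directed lithiation requires.

Step 2
Reactants: 5 (4-methoxyphenoxy)acetyl chloride
Product: 6 N-methoxy-2-(4-methoxyphenoxy)-N-methylacetamide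
Conditions: MeNHOMe·HCl, Et3N, CH2Cl2, 0 °C to rt
Reagents that add atoms: N,O-dimethylhydroxylamine hydrochloride, CNOC.Cl
Why: N-Acylation of the amine by the acid chloride (Weinreb amide formation) is routine and the aryl ether is inert.

Step 3
Reactants: 6 N-methoxy-2-(4-methoxyphenoxy)-N-methylacetamide; 7 prop-1-ynylmagnesium bromide
Product: 8 1-(4-methoxyphenoxy)pent-3-yn-2-one
Conditions: THF, −78 to 0 °C; aq NH4Cl
Reagents that add atoms: none
Why: Weinreb ketone synthesis, in which the chelated tetrahedral adduct survives until work-up so that the ynone is not attacked a second time.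

Step 4
Reactants: 8 1-(4-methoxyphenoxy)pent-3-yn-2-one
Product: 9 (2R)-1-(4-methoxyphenoxy)pent-3-yn-2-ol
Conditions: Ru[(S,S)-TsNCH(Ph)CH(Ph)NH](p-cymene) (1 mol %), i-PrOH, 25 °C
Reagents that add atoms: none
Why: Noyori asymmetric transfer hydrogenation of an alkynyl ketone under base-free conditions, where the S,S ligand should set the carbinol centre (descriptor R because CH2OAr outranks the alkynyl group).

Step 5
Reactants: 9 (2R)-1-(4-methoxyphenoxy)pent-3-yn-2-ol
Product: 10 (2R,3Z)-1-(4-methoxyphenoxy)pent-3-en-2-ol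
Conditions: H2 (1 atm), Pd/CaCO3 poisoned with Pb(OAc)2, quinoline, EtOAc, rt
Reagents that add atoms: none
Why: Lindlar-type semihydrogenation delivers hydrogen syn on the poisoned surface to give the Z alkene without touching the carbinol centre.

Step 6
Reactants: 10 (2R,3Z)-1-(4-methoxyphenoxy)pent-3-en-2-ol; 11 trichloroethene
Product: 12 1-{[(2R,3Z)-2-{[(E)-1,2-dichloroethenyl]oxy}pent-3-en-1-yl]oxy}-4-methoxybenzene
Conditions: KH (1.5 equiv), THF, 0 °C; then 11, −50 °C to rt
Reagents that add atoms: none
Why: Elimination–addition vinylic substitution, in which the alkoxide adds anti to dichloroethyne formed in situ to give the E dichlorovinyl ether; the C–O bond at the stereocenter is not broken.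

Step 7
Reactants: 12 1-{[(2R,3Z)-2-{[(E)-1,2-dichloroethenyl]oxy}pent-3-en-1-yl]oxy}-4-methoxybenzene; 4 methyl (E)-3-methoxy-2-methylprop-2-enoate
Product: 18 (5Z)-4-methoxy-5-[(2S,3E)-5-(4-methoxyphenoxy)-2-methylpent-3-en-1-ylidene]-3-methylfuran-2(5H)-one, via lithium alkynyl ether 13 (not isolated), via allyl alkynyl ether 14 (not isolated), via ketene 15 (not isolated), via vinyllithium 16 (not isolated), via lithium enolate 17 (not isolated)
Conditions: 12, n-BuLi (2.05 equiv), THF, −78 °C; 2,6-di-tert-butyl-4-methylphenol (1.05 equiv), −78 to −60 °C; then by cannula into 16 (1.2 equiv; from 4, lithium 2,2,6,6-tetramethylpiperidide, THF, −95 °C), −78 to −20 °C; aq NH4Cl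
Reagents that add atoms: none
Why: Proposed new method: elimination and Cl–Li exchange give lithium alkynyl ether 13, and protonation by the hindered phenol releases allyl alkynyl ether 14, which undergoes the low-temperature [3,3] shift of allyl alkynyl ethers (ynol-ether Claisen rearrangement, the closest known reaction type, known with alcohol or amine capture of the ketene) to form the bond between the alkyne CH and the propenyl terminus and give ketene 15. The new stereocenter is set by 1,3-chirality transfer from the R carbinol carbon through a chair transition state with the CH2OAr group pseudo-equatorial; the Z methyl group puts allylic 1,3-strain on the alternative chair, so the S centre and the E alkene should result. Vinyllithium 16, a chelated β-lithio-β-methoxyacrylate of the kind known to add to aldehydes and lactonise to methyl tetronates, then adds to the ketene carbonyl carbon in the plane of the ketene substituents from the side of the hydrogen, as organolithiums do with ketenes to give stereodefined enolates, which places the enolate oxygen of 17 cis to the branched chain. That oxygen acylates the cis ester in a 5-exo-trig closure with loss of methoxide to close the furanone ring, so the Z ylidene follows from the enolate geometry, whereas C-acylation would be a disfavoured 5-(enolendo)-exo-trig closure. The step needs complete chirality transfer (secured by the Z propenyl methyl group), the Z ylidene (secured by the size difference between hydrogen and the branched chain on the ketene carbon) and capture of the ketene by carbon and not by oxygen or nitrogen bases (secured by a phenoxide and an amine that are both too hindered to acylate).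

Step 8
Reactants: 18 (5Z)-4-methoxy-5-[(2S,3E)-5-(4-methoxyphenoxy)-2-methylpent-3-en-1-ylidene]-3-methylfuran-2(5H)-one
Product: 19 (5Z)-4-methoxy-3-methyl-5-[(2S)-2-methylpent-4-en-1-ylidene]furan-2(5H)-one
Conditions: Pd2(dba)3·CHCl3 (2.5 mol %), PBu3 (10 mol %), HCO2H, Et3N, THF, 50 °C
Reagents that add atoms: none
Why: Palladium-catalysed formate hydrogenolysis of an allylic aryl ether (ionisation of the Tsuji–Trost type by zerovalent palladium), in which the allylpalladium formate transfers hydride internally to the substituted allyl terminus with loss of CO2, giving the terminal alkene and leaving the neighbouring stereocenter untouched.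

Step 9
Reactants: 20 3-bromofuran; 21 4-bromofuran-2-carbaldehyde
Product: 23 (4-bromofuran-2-yl)(furan-3-yl)methanol (racemic), via 3-furyllithium 22 (not isolated)
Conditions: 20, n-BuLi, THF, −78 °C; then 21, −78 °C; aq NH4Cl
Reagents that add atoms: none
Why: Bromine–lithium exchange and 1,2-addition to the aldehyde, which is faster than exchange at the second bromide; the carbinol centre is removed in the next step.

Step 10
Reactants: 23 (4-bromofuran-2-yl)(furan-3-yl)methanol
Product: 24 4-bromo-2-(furan-3-ylmethyl)furan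
Conditions: Et3SiH (3 equiv), CF3CO2H, CH2Cl2, −20 to 0 °C
Reagents that add atoms: none
Why: Ionic hydrogenation, in which the carbenium ion stabilised by both furan rings is captured by hydride from the silane.

Step 11
Reactants: 24 4-bromo-2-(furan-3-ylmethyl)furan; 25 3,3-diethoxyprop-1-ene
Product: 27 4-(3,3-diethoxypropyl)-2-(furan-3-ylmethyl)furan, via alkylborane 26 (not isolated)
Conditions: 25, 9-BBN, THF, 0 °C to rt; then 24, Pd(dppf)Cl2 (5 mol %), K3PO4 (aq), DMF, 65 °C
Reagents that add atoms: none
Why: Anti-Markovnikov hydroboration followed by B-alkyl Suzuki–Miyaura coupling at the furyl bromide; the acetal is inert to both.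

Step 12
Reactants: 27 4-(3,3-diethoxypropyl)-2-(furan-3-ylmethyl)furan
Product: 28 3-[5-(furan-3-ylmethyl)furan-3-yl]propanal
Conditions: oxalic acid (aq), THF, rt
Reagents that add atoms: water, O
Why: Acetal hydrolysis under acid mild enough for the two furan rings.

Step 13
Reactants: 29 ethyltriphenylphosphonium iodide; 28 3-[5-(furan-3-ylmethyl)furan-3-yl]propanal
Product: 33 2-(furan-3-ylmethyl)-4-[(3Z)-4-iodopent-3-en-1-yl]furan, via ethylidene ylide 30 (not isolated), via iodoethylphosphonium iodide 31 (not isolated), via iodo ylide 32 (not isolated)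
Conditions: 29, n-BuLi, THF, 0 °C; I2, −78 °C; NaN(SiMe3)2, −20 °C; then 28, −78 °C to rt
Reagents that add atoms: iodine, II
Why: Wittig olefination with an α-iodo ylide (Stork–Zhao type), whose kinetically controlled oxaphosphetane should give the Z iodoalkene.

Step 14
Reactants: 19 (5Z)-4-methoxy-3-methyl-5-[(2S)-2-methylpent-4-en-1-ylidene]furan-2(5H)-one; 33 2-(furan-3-ylmethyl)-4-[(3Z)-4-iodopent-3-en-1-yl]furan
Product: 35 (5Z)-5-[(2S,6Z)-9-[5-(furan-3-ylmethyl)furan-3-yl]-2,6-dimethylnon-6-en-1-ylidene]-4-methoxy-3-methylfuran-2(5H)-one, via alkylborane 34 (not isolated)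
Conditions: 19, 9-BBN, THF, 0 °C to rt; then 33, Pd(dppf)Cl2 (5 mol %), AsPh3, Cs2CO3, DMF/H2O, rt
Reagents that add atoms: none
Why: 9-BBN should hydroborate only the terminal alkene, and the B-alkyl Suzuki–Miyaura coupling proceeds with retention at the vinyl iodide, which fixes the Z trisubstituted alkene.

Step 15
Reactants: 35 (5Z)-5-[(2S,6Z)-9-[5-(furan-3-ylmethyl)furan-3-yl]-2,6-dimethylnon-6-en-1-ylidene]-4-methoxy-3-methylfuran-2(5H)-one
Product: 36 (5Z)-5-[(2S,6Z)-9-[5-(furan-3-ylmethyl)furan-3-yl]-2,6-dimethylnon-6-en-1-ylidene]-4-hydroxy-3-methylfuran-2(5H)-one (target)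
Conditions: n-PrSLi (from n-PrSH, n-BuLi), HMPA, rt; then dilute HCl
Reagents that add atoms: none
Why: SN2 O-demethylation of the vinylogous methyl carbonate by thiolate releases the tetronic acid without touching the alkenes, the furans or the stereocenter.

**Compound list**

1 | methyl propanoate | CCC(=O)OC | starting material
2 | methyl formate | COC=O | starting material
3 | sodium enolate of methyl 2-formylpropanoate | [Na+].[O-]C=C(C)C(=O)OC | intermediate
4 | methyl (E)-3-methoxy-2-methylprop-2-enoate | CO/C=C(\C)C(=O)OC | intermediate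
5 | (4-methoxyphenoxy)acetyl chloride | COc1ccc(OCC(Cl)=O)cc1 | starting material
6 | N-methoxy-2-(4-methoxyphenoxy)-N-methylacetamide | COc1ccc(OCC(=O)N(C)OC)cc1 | intermediate
7 | prop-1-ynylmagnesium bromide | CC#C[Mg]Br | starting material
8 | 1-(4-methoxyphenoxy)pent-3-yn-2-one | CC#CC(=O)COc1ccc(OC)cc1 | intermediate
9 | (2R)-1-(4-methoxyphenoxy)pent-3-yn-2-ol | CC#C[C@@H](O)COc1ccc(OC)cc1 | intermediate
10 | (2R,3Z)-1-(4-methoxyphenoxy)pent-3-en-2-ol | C/C=C\[C@@H](O)COc1ccc(OC)cc1 | intermediate
11 | trichloroethene | ClC=C(Cl)Cl | starting material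
12 | 1-{[(2R,3Z)-2-{[(E)-1,2-dichloroethenyl]oxy}pent-3-en-1-yl]oxy}-4-methoxybenzene | C/C=C\[C@@H](O/C(Cl)=C\Cl)COc1ccc(OC)cc1 | intermediate
13 | 1-{[(2R,3Z)-2-[(lithioethynyl)oxy]pent-3-en-1-yl]oxy}-4-methoxybenzene (lithium alkynyl ether) | C/C=C\[C@@H](OC#C[Li])COc1ccc(OC)cc1 | intermediate
14 | 1-{[(2R,3Z)-2-(ethynyloxy)pent-3-en-1-yl]oxy}-4-methoxybenzene (allyl alkynyl ether) | C/C=C\[C@@H](OC#C)COc1ccc(OC)cc1 | intermediate
15 | (3S,4E)-6-(4-methoxyphenoxy)-3-methylhexa-1,4-dien-1-one (ketene) | O=C=C[C@@H](C)/C=C/COc1ccc(OC)cc1 | intermediate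
16 | methyl (E)-3-lithio-3-methoxy-2-methylprop-2-enoate (lithium cis to the ester) | CO/C([Li])=C(\C)C(=O)OC | intermediate
17 | lithium enolate from addition of 16 to 15 (enolate oxygen cis to the chain; acyl carbon cis to the ester) | [Li+].[O-]/C(=C\[C@@H](C)/C=C/COc1ccc(OC)cc1)/C(OC)=C(/C)C(=O)OC | intermediate
18 | (5Z)-4-methoxy-5-[(2S,3E)-5-(4-methoxyphenoxy)-2-methylpent-3-en-1-ylidene]-3-methylfuran-2(5H)-one | COC1=C(C)C(=O)O/C1=C\[C@@H](C)/C=C/COc1ccc(OC)cc1 | intermediate
19 | (5Z)-4-methoxy-3-methyl-5-[(2S)-2-methylpent-4-en-1-ylidene]furan-2(5H)-one | COC1=C(C)C(=O)O/C1=C\[C@@H](C)CC=C | intermediate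
20 | 3-bromofuran | Brc1ccoc1 | starting material
21 | 4-bromofuran-2-carbaldehyde | O=Cc1cc(Br)co1 | starting material
22 | 3-furyllithium | [Li]c1ccoc1 | intermediate
23 | (4-bromofuran-2-yl)(furan-3-yl)methanol (racemic) | OC(c1ccoc1)c1cc(Br)co1 | intermediate
24 | 4-bromo-2-(furan-3-ylmethyl)furan | Brc1coc(Cc2ccoc2)c1 | intermediate
25 | 3,3-diethoxyprop-1-ene | C=CC(OCC)OCC | starting material
26 | 9-(3,3-diethoxypropyl)-9-borabicyclo[3.3.1]nonane | CCOC(CCB1C2CCCC1CCC2)OCC | intermediate
27 | 4-(3,3-diethoxypropyl)-2-(furan-3-ylmethyl)furan | CCOC(CCc1coc(Cc2ccoc2)c1)OCC | intermediate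
28 | 3-[5-(furan-3-ylmethyl)furan-3-yl]propanal | O=CCCc1coc(Cc2ccoc2)c1 | intermediate
29 | ethyltriphenylphosphonium iodide | CC[P+](c1ccccc1)(c1ccccc1)c1ccccc1.[I-] | starting material
30 | ethylidenetriphenylphosphorane | CC=P(c1ccccc1)(c1ccccc1)c1ccccc1 | intermediate
31 | (1-iodoethyl)triphenylphosphonium iodide | CC(I)[P+](c1ccccc1)(c1ccccc1)c1ccccc1.[I-] | intermediate
32 | (1-iodoethylidene)triphenylphosphorane | CC(I)=P(c1ccccc1)(c1ccccc1)c1ccccc1 | intermediate
33 | 2-(furan-3-ylmethyl)-4-[(3Z)-4-iodopent-3-en-1-yl]furan | C/C(I)=C/CCc1coc(Cc2ccoc2)c1 | intermediate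
34 | (5Z)-5-[(2S)-5-(9-borabicyclo[3.3.1]nonan-9-yl)-2-methylpentylidene]-4-methoxy-3-methylfuran-2(5H)-one | COC1=C(C)C(=O)O/C1=C\[C@@H](C)CCCB1C2CCCC1CCC2 | intermediate
35 | (5Z)-5-[(2S,6Z)-9-[5-(furan-3-ylmethyl)furan-3-yl]-2,6-dimethylnon-6-en-1-ylidene]-4-methoxy-3-methylfuran-2(5H)-one | COC1=C(C)C(=O)O/C1=C\[C@@H](C)CCC/C(C)=C\CCc1coc(Cc2ccoc2)c1 | intermediate
36 | (5Z)-5-[(2S,6Z)-9-[5-(furan-3-ylmethyl)furan-3-yl]-2,6-dimethylnon-6-en-1-ylidene]-4-hydroxy-3-methylfuran-2(5H)-one | CC1=C(O)/C(=C/[C@@H](C)CCC/C(C)=C\CCc2coc(Cc3ccoc3)c2)OC1=O | target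

**Count**

Total steps: 15. Longest linear sequence: 9 steps (steps 2 to 8, then 14 and 15).

**Steps most likely to fail, with fallbacks**

Step 7. The ketene may be lost to dimerisation before the carbon nucleophile reaches it, unrearranged alkynyl ether may quench the vinyllithium by proton transfer, or the enolate may fail to close through oxygen. The fallback sets out from 12, returns at 18 and uses known reaction types only. Compound 12 is treated with n-BuLi at −78 °C and the lithium alkynyl ether is quenched with excess methanol, so that the same [3,3] shift takes place and methoxide takes up the ketene to give methyl (3R,4E)-6-(4-methoxyphenoxy)-3-methylhex-4-enoate F1 (same spatial arrangement; the descriptor changes because CH2CO2Me ranks below the vinyl group). MeNHOMe·HCl and i-PrMgCl convert it into (3R,4E)-N-methoxy-6-(4-methoxyphenoxy)-N,3-dimethylhex-4-enamide F2. Acylation of vinyllithium 16 by this Weinreb amide gives methyl (2E,6R,7E)-3-methoxy-9-(4-methoxyphenoxy)-2,6-dimethyl-4-oxonona-2,7-dienoate F3. Saponification with LiOH and acidification close the cis keto acid to 5-hydroxy-4-methoxy-5-[(2R,3E)-5-(4-methoxyphenoxy)-2-methylpent-3-en-1-yl]-3-methylfuran-2(5H)-one F4. Dehydration with (CF3CO)2O and Et3N then gives 18, the Z ylidene being the thermodynamically preferred isomer.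

Step 8. Hydride may be delivered to the wrong allyl terminus, the allylpalladium intermediate may undergo β-hydride elimination toward a triene, or the allylic centre may epimerise on heating with base. The fallback sets out from 18 and returns at 35, replacing steps 8 and 14. Diimide (2-nitrobenzenesulfonylhydrazide, Et3N) saturates the disubstituted alkene to give (5Z)-4-methoxy-5-[(2S)-5-(4-methoxyphenoxy)-2-methylpentylidene]-3-methylfuran-2(5H)-one F5. Oxidative removal of the 4-methoxyphenyl group with (NH4)2Ce(NO3)6 gives (5Z)-5-[(2S)-5-hydroxy-2-methylpentylidene]-4-methoxy-3-methylfuran-2(5H)-one F6. I2, PPh3 and imidazole give (5Z)-5-[(2S)-5-iodo-2-methylpentylidene]-4-methoxy-3-methylfuran-2(5H)-one F7. Insertion of activated Zn dust gives the alkylzinc iodide F8, and Negishi coupling with 33 under Pd(PPh3)4 gives 35.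

Step 10. Acid-induced oligomerisation of the furyl-stabilised carbenium ion may outrun hydride capture. The fallback sets out from 23 and returns at 24 without any cationic intermediate. Oxidation with MnO2 gives (4-bromofuran-2-yl)(furan-3-yl)methanone F9, and its hydrazone F10, formed with N2H4·H2O, is decomposed with KOH in diethylene glycol (Wolff–Kishner reduction) to give 24.

**Further compounds**

F1 | step 7 | methyl (3R,4E)-6-(4-methoxyphenoxy)-3-methylhex-4-enoate | COC(=O)C[C@@H](C)/C=C/COc1ccc(OC)cc1
F2 | step 7 | (3R,4E)-N-methoxy-6-(4-methoxyphenoxy)-N,3-dimethylhex-4-enamide | CON(C)C(=O)C[C@@H](C)/C=C/COc1ccc(OC)cc1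
F3 | step 7 | methyl (2E,6R,7E)-3-methoxy-9-(4-methoxyphenoxy)-2,6-dimethyl-4-oxonona-2,7-dienoate | COC(=O)/C(C)=C(/OC)C(=O)C[C@@H](C)/C=C/COc1ccc(OC)cc1
F4 | step 7 | 5-hydroxy-4-methoxy-5-[(2R,3E)-5-(4-methoxyphenoxy)-2-methylpent-3-en-1-yl]-3-methylfuran-2(5H)-one (both epimers at C5) | COC1=C(C)C(=O)OC1(O)C[C@@H](C)/C=C/COc1ccc(OC)cc1
F5 | step 8 | (5Z)-4-methoxy-5-[(2S)-5-(4-methoxyphenoxy)-2-methylpentylidene]-3-methylfuran-2(5H)-one | COC1=C(C)C(=O)O/C1=C\[C@@H](C)CCCOc1ccc(OC)cc1
F6 | step 8 | (5Z)-5-[(2S)-5-hydroxy-2-methylpentylidene]-4-methoxy-3-methylfuran-2(5H)-one | COC1=C(C)C(=O)O/C1=C\[C@@H](C)CCCO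
F7 | step 8 | (5Z)-5-[(2S)-5-iodo-2-methylpentylidene]-4-methoxy-3-methylfuran-2(5H)-one | COC1=C(C)C(=O)O/C1=C\[C@@H](C)CCCI
F8 | step 8 | [(4S,5Z)-5-(3-methoxy-4-methyl-5-oxofuran-2(5H)-ylidene)-4-methylpentyl]zinc iodide | COC1=C(C)C(=O)O/C1=C\[C@@H](C)CCC[Zn]I
F9 | step 10 | (4-bromofuran-2-yl)(furan-3-yl)methanone | O=C(c1ccoc1)c1cc(Br)co1
F10 | step 10 | (4-bromofuran-2-yl)(furan-3-yl)methanone hydrazone | NN=C(c1ccoc1)c1cc(Br)co1
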